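All constants stand for no real mixture; the run is a simulation.

The ratio of electrophile charged to electrophile left at the end is 5.00 for this flask at the asked time.

electrophile 0.10 M; gas 4.3 mM (held); scavenger 0.0800 M; time 10 h

    electrophile + nucleophile → acid set free + product (k1 = 2.7 L mol⁻¹ h⁻¹)
    nucleophile + acid set free ⇌ protonated nucleophile, settled at all times (K2 = 1500 L mol⁻¹)
    acid set free + free base ⇌ salt of the base, settled at all times (K3 = 2.8 × 10⁶ L mol⁻¹)
    nucleophile ⇌ dormant form (K4 = 0.73, k4 = 0.32 h⁻¹)
    gas ⇌ free base, rate k5*(csat - [free base]) (k5 = 19 h⁻¹, csat = 4.3 mM)
    electrophile + acid set free ⇌ idle adduct, settled at all times (K6 = 4.0 L mol⁻¹)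
    acid set free + scavenger → scavenged by-product (k7 = 250 L mol⁻¹ h⁻¹)

- the concentration of nucleophile at which the part of the electrophile that has reacted at 10 h is just 80%, in M

- for acid set free the idle adduct is counted in
- at the start none of free base is dissolved
- the amount of nucleophile is what is sought; it is there from the start
- what has gone from electrophile into another species counts as reacted, even if it can come back
- run time (flask): 10 h

- I count the first step as the electrophile's way out and set protonated nucleophile and idle adduct aside. With rate constant 2.7 L mol⁻¹ h⁻¹, the electrophile then falls at each moment as a pseudo-first-order decay, so the logarithm of that ratio equals 2.7 L mol⁻¹ h⁻¹ times the time integral of c(nucleophile).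
- Dividing by 2.7 L mol⁻¹ h⁻¹ and 10 h gives the required mean free nucleophile, the time-averaged c(nucleophile) that the run must hold: 0.0596 M.
- The dormant balance leaves a free share of 0.578, and its relaxation half-life of 0.914 h is shorter than the run. The delay in reaching that balance adds 0.0556 of the charge to the mean.
- For a first bracket, a charge with no nucleophile used needs 0.0941 M. Ignoring the delay and subtracting the full 0.0800 M used from the start needs 0.183 M.
- To tighten it, take the mean amount used, which enters multiplied by the free share. A plain exponential gives 0.0503 M, which I take as the low estimate, and I take 0.0800 M as the high one.
- By this reckoning, the charge of nucleophile lies between 0.140 M and 0.167 M.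
- The forecast of 0.153 M, with range 0.14 M to 0.17 M, rests on "a rough hand integration brackets the 80% point" and stands inside my bracket.
- The simulation of this flask gives a nucleophile charge of 0.154 M, which lies within the bracket. That nucleophile charge over the electrophile charged is 1.54.
- In this flask, 26.6% of the charged nucleophile is still free at 10.0 h, which is 0.0410 M, less than the required mean.
- Applied to the 63.5% of electrophile used by 5.00 h, the same rule gives a mean free nucleophile of 0.0747 M over that stretch, more than the 0.0596 M over the whole run.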